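One mole of Sub turned into Prd2 costs two moles of Rgt, one spent in the step and one held as Rgt.Byp by the Byp set free, for as long as that Byp stays bound.

    Sub + Rgt → Byp + Prd2 (k1 = 2.0 /M/h)
    Rgt + Byp ⇌ Rgt.Byp, settled at all times (K2 = 1.0 × 10⁵ /M)
    Byp + Bse ⇌ Byp.Bse (K3 = 600 /M, k3 = 19 /M/h)
    2 Bse → Prd (k4 = 3.0 /M/h)
    Sub + Tsp → Sub.Tsp (k5 = 4.1 /M/h)
    Byp → Byp2 (k6 = 0.086 /h)

Sub 0.050 M; Rgt 0.0650 M; Bse 0.0400 M; Tsp 0.0100 M; time 10 d

* part of the Sub that has reacted at 10 d
* share of the unused Rgt that is free and not bound as Rgt.Byp, at 10 d

In the first instants Sub, charged in the smaller amount against Rgt, leaves along two paths, the one to Prd2 going 3.2 times as fast as the one to Sub.Tsp. Each Byp formed meets Rgt and Bse, and the binding power of Rgt as charged stands 271 times over that of Bse, so Byp goes to Rgt, while Bse destroys itself with a first half-life by that step alone of 4.17 h, short against the run.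

In the middle, Tsp is counted whole, since its half-life with Sub as charged, 3.38 h, is short against the run. With x of Prd2 formed and each Byp held as Rgt.Byp, the free Rgt is the charged c(Rgt) − 2x, which this reckoning brings to zero at x = 0.0325 M, less than the Sub that Tsp leaves, so Rgt, though charged in excess, is the limiting reagent. Hence, in charges, (c(Tsp) + c(Rgt)/2)/c(Sub) = 85.0%, the titration reach, the part of the charged Sub reckoned as used once Tsp has taken its share and Rgt is spent or bound with each Byp still held.

Towards the end, the flask moves on what leaves Rgt.Byp: free Byp goes to Byp2 with a half-life by that step alone of 0.34 d, short against the run, and each Byp that leaves Rgt.Byp this way returns one Rgt, which by the balance is worth 0.5 Sub more. This reckoning therefore commits to c somewhat above the reach and gives no figure for fr.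

The forecast, holding that “each Byp formed locks up a second Rgt”, gives 88.5% and 3.4%, its c above this reach. The simulation gives 89.0% and 3.38%.

The flask has not come to rest at 10 d: c stands above the reach, and the balance of Rgt, the reach plus 0.5 Sub for each Byp not held as Rgt.Byp (0.00459 M as Byp2, 1.44 × 10⁻⁴ M as Byp.Bse, 2.86 × 10⁻⁴ M free), less 0.5 for each free Rgt, comes to 89.0%. At 100 d the flask holds 0% of its Sub, so c is 100%; Byp2 has grown to 0.0219 M, Rgt.Byp has fallen from 0.0295 M to 0.0181 M, and free Rgt has risen from 1.59% to 10.6% of its charge.

In the neighbour flask charged with 0.12 M of Sub, the reach is 35.4%. That flask gives 43.5% at 10 d, 8.1 percentage points above its reach, and in that flask the same balance, with 0.0182 M of Byp2, 5.75 × 10⁻⁴ M of Byp.Bse and 8.64 × 10⁻⁴ M of free Byp, less its free Rgt, counts for 8.06% of its Sub.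

The rate constants were set for the occasion, and the outcome is calculated.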